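**Plan**

1. Numbering used below: oxolane O1, C2 (3,4-dimethoxyphenyl, S), C3 (CH3, S), C4 (CH3, R), C5 (4-hydroxy-3,5-dimethoxyphenyl, R). The two aryl groups are cis to each other and each is trans to the methyl next to it.
2. Retrosynthesis: cut O1–C5 (quinone methide closure), then the C5–aryl bond (aryllithium plus lactol), then the C2–aryl bond (acylation of an arylzinc). This leaves C2–C5 with both methyls as meso-2,3-dimethylsuccinic anhydride.
3. Forward: meso anhydride, desymmetrising arylation, ketone reduction with lactonisation (a temporary lactone, opened again by the aryl addition), lactol, open-chain 1,4-diol, desilylation, then closure of the oxolane, the only non-aromatic ring, as the last ring.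
4. Enabling feature: the free hydroxyl at C4 of the 3,5-dimethoxyphenyl ring is para to the ring carbon bonded to C5. C5 can therefore become the exocyclic carbon of a p-quinone methide, the electrophile presumed in the biosynthesis of 7,7'-epoxylignans, and the oxygen on C2 adds to it.
5. Stereochemistry: C3/C4 relative configuration comes from the meso anhydride, and their absolute configuration from the catalyst-controlled choice between its two carbonyls. C2 comes from Felkin–Anh hydride addition, and C5 from the quinone methide closure under control of the C4 methyl.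

Key step: step 8

Assumption: in step 2 the ligand antipode is the one that directs the aryl group to the carbonyl giving the (2R,3S) keto acid; the sense of induction is to be confirmed on lactone 8 before the route is continued.

**Route**

Step 1
Reactants: 1 meso-2,3-dimethylsuccinic acid
Product: 2 cis-2,3-dimethylsuccinic anhydride (meso, (3R,4S)-3,4-dimethyloxolane-2,5-dione)
Conditions: AcCl (neat), reflux; volatiles removed under vacuum
Reagents that add atoms: none
Why: Cyclodehydration of a 1,4-diacid through the mixed anhydride breaks no bond at either stereocentre and is non-basic, so the meso (cis) configuration should be kept.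

Step 2
Reactants: 2 cis-2,3-dimethylsuccinic anhydride; 3 4-bromo-1,2-dimethoxybenzene
Product: 6 (2R,3S)-4-(3,4-dimethoxyphenyl)-2,3-dimethyl-4-oxobutanoic acid, via 3,4-dimethoxyphenyllithium 4 (not isolated), via (3,4-dimethoxyphenyl)zinc trifluoromethanesulfonate 5 (not isolated)
Conditions: 3, n-BuLi, THF, −78 °C; Zn(OTf)2, −78 °C to rt; then 2, [Rh(cod)Cl]2 (4 mol %), TADDOL-derived N,N-dimethylphosphoramidite (8 mol %), THF/DMF, 50 °C; 1 M HCl work-up
Reagents that add atoms: none
Why: Enantioselective desymmetrising acyl cross-coupling of a meso cyclic anhydride, in which monovalent rhodium inserts under ligand control into one of the two enantiotopic acyl–oxygen bonds and the arylzinc transmetalates before reductive elimination, so both methyl centres are retained and the choice of carbonyl fixes the (2R,3S) configuration.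

Step 3
Reactants: 6 (2R,3S)-4-(3,4-dimethoxyphenyl)-2,3-dimethyl-4-oxobutanoic acid
Product: 8 (3R,4S,5S)-5-(3,4-dimethoxyphenyl)-3,4-dimethyloxolan-2-one, via (2R,3S,4S)-4-(3,4-dimethoxyphenyl)-4-hydroxy-2,3-dimethylbutanoic acid 7 (not isolated)
Conditions: LiBH(s-Bu)3 (2.3 equiv), THF, −78 °C; then 2 M HCl, rt
Reagents that add atoms: none
Why: Felkin–Anh-controlled reduction, in which the bulky hydride attacks the aryl ketone anti to the CH(CH3)CO2Li branch and past the small hydrogen, should give the anti alcohol 7 (new 4S centre), which lactonises on acidification to the 3,4-cis-4,5-trans lactone.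

Step 4
Reactants: 8 (3R,4S,5S)-5-(3,4-dimethoxyphenyl)-3,4-dimethyloxolan-2-one
Product: 9 (3R,4S,5S)-5-(3,4-dimethoxyphenyl)-3,4-dimethyloxolan-2-ol (anomer mixture)
Conditions: i-Bu2AlH (1.1 equiv), CH2Cl2, −78 °C; aqueous work-up
Reagents that add atoms: none
Why: Partial reduction of a γ-lactone to the lactol, whose tetrahedral aluminium hemiacetal is stable at −78 °C and so should not be reduced further; the anomeric centre is of no consequence.

Step 5
Reactants: 10 4-bromo-2,6-dimethoxyphenol
Product: 11 (4-bromo-2,6-dimethoxyphenoxy)(tert-butyl)dimethylsilane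
Conditions: TBSCl, imidazole, DMF, rt
Reagents that add atoms: tert-butyldimethylsilyl chloride (TBSCl), CC(C)(C)[Si](C)(C)Cl
Why: Standard imidazole-promoted silylation of a phenol, which masks the acidic hydroxyl for the bromine–lithium exchange of step 6.

Step 6
Reactants: 9 (3R,4S,5S)-5-(3,4-dimethoxyphenyl)-3,4-dimethyloxolan-2-ol; 11 (4-bromo-2,6-dimethoxyphenoxy)(tert-butyl)dimethylsilane
Product: 13 (1S,2S,3R)-4-[4-(tert-butyldimethylsilyloxy)-3,5-dimethoxyphenyl]-1-(3,4-dimethoxyphenyl)-2,3-dimethylbutane-1,4-diol (both C4 epimers), via [4-(tert-butyldimethylsilyloxy)-3,5-dimethoxyphenyl]lithium 12 (not isolated)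
Conditions: 11 (2.5 equiv), n-BuLi (2.5 equiv), THF, −78 °C; then 9, −78 to 0 °C; aq. NH4Cl
Reagents that add atoms: none
Why: Addition of an aryllithium to a lactol, in which the first equivalent deprotonates and opens the lactol and the second adds to the aldehyde; the new carbinol centre forms unselectively, which is harmless because it becomes planar in step 8.

Step 7
Reactants: 13 the silyl-protected diol
Product: 14 (1S,2S,3R)-1-(3,4-dimethoxyphenyl)-4-(4-hydroxy-3,5-dimethoxyphenyl)-2,3-dimethylbutane-1,4-diol (both C4 epimers)
Conditions: Bu4NF (1.1 equiv), THF, 0 °C; then AcOH (1.2 equiv)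
Reagents that add atoms: none
Why: Fluoride cleavage of an aryl silyl ether, driven by the Si–F bond and the good phenoxide leaving group, should leave both benzylic alcohols untouched under these cold, non-acidic conditions.

Step 8
Reactants: 14 the phenolic 1,4-diol
Product: 16 4-[(2R,3R,4S,5S)-5-(3,4-dimethoxyphenyl)-3,4-dimethyloxolan-2-yl]-2,6-dimethoxyphenol (the target), via p-quinone methide 15 (not isolated)
Conditions: camphorsulfonic acid (10 mol %), CH2Cl2 (0.01 M), 4 Å molecular sieves, 0 °C to rt
Reagents that add atoms: none
Why: The acid protonates the carbinol oxygen on the carbon attached to the 4-hydroxy-3,5-dimethoxyphenyl ring and water leaves with push from the para hydroxyl, giving the neutral p-quinone methide 15 in which that carbon is planar, so both carbinol epimers of 14 converge on one intermediate, and the veratryl carbinol oxygen then adds to the exocyclic methide carbon (oxa-1,6-conjugate addition) with return of the phenol. The closest known reaction type is the acid-mediated cyclodehydration of 1,4-diarylbutane-1,4-diols to 2,5-diaryloxolanes through an oxygen-stabilised benzylic cation, and the event retraces the ring closure presumed in the biosynthesis of 7,7'-epoxylignans. The oxolane closes in the 5-exo-trig mode, the nucleophilic oxygen attacking the exocyclic end of the C=C bond. The new centre C5 is controlled by the neighbouring C4 methyl: with the C4–H bond eclipsing the methide plane (least allylic 1,3-strain) the oxygen reaches the face that places the aryl group trans to that methyl, and since the addition is reversible under the acid the more stable 4,5-trans oxolane (R at C5) should accumulate. The step needs ionisation at only one of two benzylic carbinols, and the free phenol secures this because only that ring can lose water as a neutral quinone methide under a weak acid, so the C2–O bond is never broken and C2 keeps its S configuration. High dilution and low temperature are chosen to hold back Friedel–Crafts capture of the methide by the dimethoxyphenyl ring and intermolecular addition.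

**Compound list**

1 | meso-2,3-dimethylsuccinic acid | OC(=O)[C@@H](C)[C@@H](C)C(=O)O | starting material
2 | cis-2,3-dimethylsuccinic anhydride, (3R,4S)-3,4-dimethyloxolane-2,5-dione (meso) | O=C1OC(=O)[C@H](C)[C@@H]1C | intermediate
3 | 4-bromo-1,2-dimethoxybenzene | COc1ccc(Br)cc1OC | starting material
4 | 3,4-dimethoxyphenyllithium | COc1ccc([Li])cc1OC | intermediate
5 | (3,4-dimethoxyphenyl)zinc trifluoromethanesulfonate | COc1ccc([Zn]OS(=O)(=O)C(F)(F)F)cc1OC | intermediate
6 | (2R,3S)-4-(3,4-dimethoxyphenyl)-2,3-dimethyl-4-oxobutanoic acid | COc1ccc(C(=O)[C@@H](C)[C@@H](C)C(=O)O)cc1OC | intermediate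
7 | (2R,3S,4S)-4-(3,4-dimethoxyphenyl)-4-hydroxy-2,3-dimethylbutanoic acid | COc1ccc([C@@H](O)[C@@H](C)[C@@H](C)C(=O)O)cc1OC | intermediate
8 | (3R,4S,5S)-5-(3,4-dimethoxyphenyl)-3,4-dimethyloxolan-2-one (3,4-cis, 4,5-trans) | COc1ccc([C@H]2OC(=O)[C@H](C)[C@@H]2C)cc1OC | intermediate
9 | (3R,4S,5S)-5-(3,4-dimethoxyphenyl)-3,4-dimethyloxolan-2-ol (anomer mixture) | COc1ccc([C@H]2OC(O)[C@H](C)[C@@H]2C)cc1OC | intermediate
10 | 4-bromo-2,6-dimethoxyphenol | COc1cc(Br)cc(OC)c1O | starting material
11 | (4-bromo-2,6-dimethoxyphenoxy)(tert-butyl)dimethylsilane | COc1cc(Br)cc(OC)c1O[Si](C)(C)C(C)(C)C | intermediate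
12 | [4-(tert-butyldimethylsilyloxy)-3,5-dimethoxyphenyl]lithium | COc1cc([Li])cc(OC)c1O[Si](C)(C)C(C)(C)C | intermediate
13 | (1S,2S,3R)-4-[4-(tert-butyldimethylsilyloxy)-3,5-dimethoxyphenyl]-1-(3,4-dimethoxyphenyl)-2,3-dimethylbutane-1,4-diol (C4 epimer mixture) | COc1ccc([C@@H](O)[C@@H](C)[C@@H](C)C(O)c2cc(OC)c(O[Si](C)(C)C(C)(C)C)c(OC)c2)cc1OC | intermediate
14 | (1S,2S,3R)-1-(3,4-dimethoxyphenyl)-4-(4-hydroxy-3,5-dimethoxyphenyl)-2,3-dimethylbutane-1,4-diol (C4 epimer mixture) | COc1ccc([C@@H](O)[C@@H](C)[C@@H](C)C(O)c2cc(OC)c(O)c(OC)c2)cc1OC | intermediate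
15 | p-quinone methide, 4-[(2S,3S,4S)-4-(3,4-dimethoxyphenyl)-4-hydroxy-2,3-dimethylbutylidene]-2,6-dimethoxycyclohexa-2,5-dien-1-one | COc1ccc([C@@H](O)[C@@H](C)[C@@H](C)C=C2C=C(OC)C(=O)C(OC)=C2)cc1OC | intermediate
16 | 4-[(2R,3R,4S,5S)-5-(3,4-dimethoxyphenyl)-3,4-dimethyloxolan-2-yl]-2,6-dimethoxyphenol | COc1ccc([C@H]2O[C@@H](c3cc(OC)c(O)c(OC)c3)[C@H](C)[C@@H]2C)cc1OC | target

**Count**

Total step count: 8. Longest linear sequence: 7 steps (steps 1, 2, 3, 4, 6, 7, 8) from meso-2,3-dimethylsuccinic acid 1; step 5 is a one-step side branch.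

**Steps most likely to fail, with fallbacks**

Step 2. The desymmetrisation may give insufficient enantioselectivity or the wrong sense with the electron-rich arylzinc, and the α-centre of the aryl ketone may erode at 50 °C. The fallback sets out from 2 and comes back at 8; it separates the choice of carbonyl from the carbon–carbon bond formation.
- Alkaloid-mediated methanolysis of 2 (quinidine or quinine, whichever gives the needed antipode, MeOH, toluene, −55 °C) should give the hemiester (2S,3R)-4-methoxy-2,3-dimethyl-4-oxobutanoic acid F1, whose ee could be raised by crystallisation of an amine salt.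
- 1-Chloro-N,N,2-trimethylpropenylamine (CH2Cl2, 0 °C, neutral) should convert it into methyl (2R,3S)-4-chloro-2,3-dimethyl-4-oxobutanoate F2.
- Acylation of arylzinc 5 with F2 under Pd(PPh3)4 catalysis (zerovalent palladium, THF, 0 °C to rt; Negishi acylation) should give methyl (2R,3S)-4-(3,4-dimethoxyphenyl)-2,3-dimethyl-4-oxobutanoate F3.
- LiBH(s-Bu)3 (THF, −78 °C) should then give methyl (2R,3S,4S)-4-(3,4-dimethoxyphenyl)-4-hydroxy-2,3-dimethylbutanoate F4 as its alkoxide, which closes onto the ester on warming to give lactone 8.

Step 8. The veratryl carbinol may ionise in competition, with loss of the C2 configuration or Friedel–Crafts closure to an aryltetralin; the kinetic closure may occur on the wrong face; the quinone methide may oligomerise. The fallback sets out from 9 and comes back at 16; it keeps the lactol ring of 9 and introduces the phenolic aryl group last by carbon–carbon bond formation.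
- BF3·OEt2 (CH2Cl2, −78 to −20 °C) should ionise 9 to the cyclic oxocarbenium ion (2S,3S,4R)-2-(3,4-dimethoxyphenyl)-3,4-dimethyl-3,4-dihydro-2H-furan-1-ium F7.
- Commercial 2,6-dimethoxyphenol should attack F7 through its carbon para to the hydroxyl and anti to the adjacent methyl (Friedel–Crafts C-arylation of a lactol), giving 16 directly without a protecting group.

Step 3. Poor facial selectivity in the hydride addition would give the 4,5-cis lactone. The fallback sets out from 6 and comes back at 8; it gives up kinetic control for thermodynamic control.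
- NaBH4 (MeOH, 0 °C; HCl work-up) should give, beside 7 and 8, the epimeric hydroxy acid (2R,3S,4R)-4-(3,4-dimethoxyphenyl)-4-hydroxy-2,3-dimethylbutanoic acid F5 and from it the 4,5-cis lactone (3R,4S,5R)-5-(3,4-dimethoxyphenyl)-3,4-dimethyloxolan-2-one F6.
- CF3CO2H in CH2Cl2 at rt should then reversibly ionise the benzylic C5–O bond (p-methoxy-stabilised cation recaptured by the carboxyl group), which should funnel F6 into the more stable 4,5-trans lactone 8 without touching C3 or C4.

**Further compounds**

F1 | step 2 | (2S,3R)-4-methoxy-2,3-dimethyl-4-oxobutanoic acid | OC(=O)[C@@H](C)[C@@H](C)C(=O)OC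
F2 | step 2 | methyl (2R,3S)-4-chloro-2,3-dimethyl-4-oxobutanoate | ClC(=O)[C@@H](C)[C@@H](C)C(=O)OC
F3 | step 2 | methyl (2R,3S)-4-(3,4-dimethoxyphenyl)-2,3-dimethyl-4-oxobutanoate | COc1ccc(C(=O)[C@@H](C)[C@@H](C)C(=O)OC)cc1OC
F4 | step 2 | methyl (2R,3S,4S)-4-(3,4-dimethoxyphenyl)-4-hydroxy-2,3-dimethylbutanoate | COc1ccc([C@@H](O)[C@@H](C)[C@@H](C)C(=O)OC)cc1OC
F5 | step 3 | (2R,3S,4R)-4-(3,4-dimethoxyphenyl)-4-hydroxy-2,3-dimethylbutanoic acid | COc1ccc([C@H](O)[C@@H](C)[C@@H](C)C(=O)O)cc1OC
F6 | step 3 | (3R,4S,5R)-5-(3,4-dimethoxyphenyl)-3,4-dimethyloxolan-2-one | COc1ccc([C@@H]2OC(=O)[C@H](C)[C@@H]2C)cc1OC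
F7 | step 8 | (2S,3S,4R)-2-(3,4-dimethoxyphenyl)-3,4-dimethyl-3,4-dihydro-2H-furan-1-ium | COc1ccc([C@H]2[O+]=C[C@H](C)[C@@H]2C)cc1OC
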